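**Direct plan and its weak points**

A direct plan would keep ring A from the start: phloroacetophenone would be benzylated at its 4-OH to the monobenzyl ether A1, and A1 would be condensed with 4-benzyloxybenzaldehyde to the chalcone A2.
An iminium-catalysed Friedel–Crafts addition of ring A of A2 to cinnamaldehyde, with lactol and flavanone closure, would give the tricyclic lactol A3; oxidation would give the lactone A4 and hydrogenolysis the target.
Its weakest step would be the alkylation/lactol/flavanone cascade: a chelated, acyl-deactivated phloroglucinol would have to act as the nucleophile in an untested reaction.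
In the same step the flavanone ring would close with no control over its stereocentre; that ring and that centre would be made only to be destroyed.
The step one would least like to run late would be the last one: it would have to cleave two benzyl ethers and reopen the flavanone by hydrogenolysis without reducing the ketone or letting the lactone migrate to the freed 5-OH.
The monobenzylation to A1 (one hydroxyl of three) and the slow chalcone condensation to A2 would be two steps of selectivity management for little gain in complexity.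

**Plan of the new route**

Ring A carries oxygen on C5, C7 and C8a and carbon or hydrogen on C4a, C6 and C8; it is the Claisen-folded form of a tetraketide whose lactone-folded form is a 4-alkoxy-6-(2-oxoalkyl)-2-pyranone.
The retrosynthesis cuts O1–C2, then C8–C8a of ring A, then C8–C(acyl), then C4–C4a, and arrives at triacetic acid lactone, cinnamaldehyde and a 3-arylpropanoic amide.
Forward, C4 is set on the pyranone, whose C3 is its only nucleophilic carbon, so the C4–C4a bond and the stereocentre exist before ring A does; the lactol ring formed with it is a temporary tether and is opened again.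
Ring A is made next by alkoxide opening and Claisen reclosure of the pyranone: the pyranone carbonyl oxygen becomes O1, the ring oxygen the 7-OH, and the benzylated O4 becomes O5.
The lactone ring of the target closes last, at the only free hydroxyl beside the propanoate chain.
Ring A is never used as a nucleophile, no flavanone ring or benzylic centre is made only to be removed, and the last step is a plain debenzylation.

Key step: step 6

Remark: the facial sense in step 1 is taken from the usual iminium model (attack anti to the shielding group on the E-iminium ion); NaOCH2Ph is taken as its commercial 1 M solution in benzyl alcohol. Locants C2 to C8a and O1 are those of the target; "pyranone C2 to C6, O4" are those of the 2-pyranone.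

**Step 1**
Reactants: 1 4-hydroxy-6-methyl-2H-pyran-2-one (triacetic acid lactone); 2 (2E)-3-phenylprop-2-enal (cinnamaldehyde)
Product: 4 (4R)-2-hydroxy-7-methyl-4-phenyl-3,4-dihydro-2H,5H-pyrano[4,3-b]pyran-5-one (both C2 epimers), via open-chain aldehyde 3 (not isolated)
Conditions: 2 (1.2 equiv), (R)-2-[diphenyl(trimethylsilyloxy)methyl]pyrrolidine (10 mol %), CH2Cl2, 0 °C
Reagents that add atoms: none
Why: Iminium-catalysed Michael addition/hemiacetalisation, known for 4-hydroxy-2-pyranones and 4-hydroxycoumarins with enals: pyranone C3 adds to the Re face of the β-carbon of the E-iminium ion, the Si face being shielded by the diphenyl(silyloxy)methyl group of the R catalyst, which sets C4 as R, and the aldehyde 3 is trapped by the 4-OH as lactol.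

**Step 2**
Reactants: 4 (4R)-2-hydroxy-7-methyl-4-phenyl-3,4-dihydro-2H,5H-pyrano[4,3-b]pyran-5-one
Product: 5 (4R)-7-methyl-4-phenyl-3,4-dihydro-2H,5H-pyrano[4,3-b]pyran-2,5-dione
Conditions: TEMPO (10 mol %), PhI(OAc)2 (1.3 equiv), CH2Cl2, rt
Reagents that add atoms: none
Why: Oxoammonium oxidation of a lactol to the lactone; there is no other oxidisable group, C4 is β to the new carbonyl and not enolisable, so it stays R, and the lactol centre disappears.

**Step 3**
Reactants: 5 (4R)-7-methyl-4-phenyl-3,4-dihydro-2H,5H-pyrano[4,3-b]pyran-2,5-dione; 6 potassium tert-butoxide; 7 benzyl bromide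
Product: 9 tert-butyl (3R)-3-[4-(benzyloxy)-6-methyl-2-oxo-2H-pyran-3-yl]-3-phenylpropanoate, via potassium pyranolate 8 (not isolated)
Conditions: KOtBu (1.05 equiv), t-BuOH (5 equiv), THF, −20 → 0 °C; then BnBr (1.3 equiv), DMF, rt
Reagents that add atoms: potassium tert-butoxide, CC(C)(C)[O-].[K+]; benzyl bromide, BrCc1ccccc1
Why: Acyl transfer followed by Williamson etherification: the C2 lactone of 5 is the enol ester of a vinylogous acid (leaving group pKa about 5), so tert-butoxide opens it (directly or through the ketene, both giving the same ester) and leaves the pyranone carbonyl alone, and the pyranolate 8 is benzylated at O4 as in the known O-alkylation of triacetic acid lactone, C3 being blocked; C4 is untouched.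

**Step 4**
Reactants: 10 3-[4-(benzyloxy)phenyl]propanoic acid; 11 N,O-dimethylhydroxylamine hydrochloride
Product: 13 3-[4-(benzyloxy)phenyl]-N-methoxy-N-methylpropanamide, via acyl imidazole 12 (not isolated)
Conditions: 1,1'-carbonyldiimidazole (1.1 equiv), CH2Cl2, rt; then 11 (1.2 equiv), rt
Reagents that add atoms: N,O-dimethylhydroxylamine hydrochloride, CNOC.Cl
Why: Standard Weinreb amide formation through the acyl imidazole; no stereocentre is involved.

**Step 5**
Reactants: 9 tert-butyl (3R)-3-[4-(benzyloxy)-6-methyl-2-oxo-2H-pyran-3-yl]-3-phenylpropanoate; 13 3-[4-(benzyloxy)phenyl]-N-methoxy-N-methylpropanamide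
Product: 14 tert-butyl (3R)-3-{4-(benzyloxy)-6-{4-[4-(benzyloxy)phenyl]-2-oxobutyl}-2-oxo-2H-pyran-3-yl}-3-phenylpropanoate
Conditions: LiN(SiMe3)2 (1.05 equiv), THF, −78 °C; then 13 (1.2 equiv), −78 → −20 °C; aq. NH4Cl
Reagents that add atoms: none
Why: Lateral metalation of the 6-methyl group of a 4-alkoxy-2-pyranone and C-acylation, a known reaction type: these protons, vinylogous to the lactone carbonyl, should be several pK units more acidic than the α-protons of the hindered tert-butyl ester, and the Weinreb amide gives a stable chelated adduct, so one equivalent of base suffices and the product cannot quench the anion; C4 is untouched.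

**Step 6**
Reactants: 14 tert-butyl (3R)-3-{4-(benzyloxy)-6-{4-[4-(benzyloxy)phenyl]-2-oxobutyl}-2-oxo-2H-pyran-3-yl}-3-phenylpropanoate
Product: 16 tert-butyl (3R)-3-{6-(benzyloxy)-3-{3-[4-(benzyloxy)phenyl]propanoyl}-2,4-dihydroxyphenyl}-3-phenylpropanoate, via ring-opened enoate 15 (not isolated)
Conditions: NaOCH2Ph (3 equiv, 1 M in BnOH), THF, rt → 50 °C; then cold 1 M HCl
Reagents that add atoms: none
Why: Proposed new method: benzyloxide first removes a proton from the side-chain CH2 and then adds to the lactone carbonyl (pyranone C2), the ring opens with a diketone enolate oxygen as leaving group to the (E)-enoate 15, whose ring-derived double bond holds the benzyl ester beside the 5,7-diketone, and the diketonate carbon (future C8) then acylates itself on that ester (future C8a) with loss of benzyloxide, after which the cyclohexadienone enolises at once to the aromatic ring. The closest known reactions are the base-induced Claisen cyclisation of 3,5,7-trioxoalkanoic esters and of 4-hydroxy-6-(2-oxoalkyl)-2-pyranones to acylphloroglucinols and the alkoxide opening of 4-methoxy-2-pyranones to 3-methoxy-5-oxoalk-2-enoates; new is their combination on an O4-alkylated, C3-substituted pyranone, whose monoanion should be more electrophilic than the dianions of the 4-hydroxy cases. The one ring closed is the carbocyclic ring A, by a 6-exo-trig Claisen (Dieckmann-type) C-acylation that forms C8–C8a and is made irreversible by aromatisation. No stereocentre is formed; C4 carries no acidic hydrogen and cannot be lost by a retro-Michael reaction, because O4 is etherified and the tert-butyl ester is neither enolised nor exchanged by alkoxide, so it stays R. The step needs Claisen instead of aldol closure and a fixed place for each oxygen: the C3 substituent makes the aldol mode (pyranone C3 onto the side-chain ketone) a reversible dead end that cannot aromatise, the former lactone carbonyl oxygen appears as the only free hydroxyl next to the propanoate chain (future O1), the ring oxygen becomes the 7-OH and O4 stays a benzyl ether (future O5). Benzyloxide is used so that addition–elimination at pyranone C4 is degenerate, and retro-Claisen loss of the side chain is held back because its keto group is present as the enolate in this medium.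

**Step 7**
Reactants: 16 tert-butyl (3R)-3-{6-(benzyloxy)-3-{3-[4-(benzyloxy)phenyl]propanoyl}-2,4-dihydroxyphenyl}-3-phenylpropanoate
Product: 18 (4R)-5-(benzyloxy)-8-{3-[4-(benzyloxy)phenyl]propanoyl}-7-hydroxy-4-phenyl-3,4-dihydro-2H-chromen-2-one, via carboxylic acid 17 (not isolated)
Conditions: TsOH·H2O (20 mol %), toluene, 80 °C
Reagents that add atoms: none
Why: Acid-catalysed loss of isobutene from the tert-butyl ester, then intramolecular Fischer esterification: of the two oxygens ortho to the side chain only the 2-OH of 16 (future O1) is free, O5 being benzylated, and the 4-OH is out of reach, so a single lactone should form; C4 is not enolisable and stays R.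

**Step 8**
Reactants: 18 (4R)-5-(benzyloxy)-8-{3-[4-(benzyloxy)phenyl]propanoyl}-7-hydroxy-4-phenyl-3,4-dihydro-2H-chromen-2-one
Product: 19 (4R)-5,7-dihydroxy-8-[3-(4-hydroxyphenyl)propanoyl]-4-phenyl-3,4-dihydro-2H-chromen-2-one
Conditions: H2 (1 atm), Pd/C (10 wt % Pd), EtOAc, rt
Reagents that add atoms: none
Why: Hydrogenolysis of two aryl benzyl ethers; the chelated aryl ketone, the lactone and C4 (no heteroatom on it) should survive at 1 atm, and the neutral aprotic medium offers no base or nucleophile to help the lactone migrate to the freed 5-OH; C4 stays R.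

**Compound list**
1 | 4-hydroxy-6-methyl-2H-pyran-2-one (triacetic acid lactone) | Cc1cc(O)cc(=O)o1 | starting material
2 | (2E)-3-phenylprop-2-enal (cinnamaldehyde) | O=C/C=C/c1ccccc1 | starting material
3 | (3R)-3-(4-hydroxy-6-methyl-2-oxo-2H-pyran-3-yl)-3-phenylpropanal | O=CC[C@H](c1ccccc1)c1c(O)cc(C)oc1=O | intermediate
4 | (4R)-2-hydroxy-7-methyl-4-phenyl-3,4-dihydro-2H,5H-pyrano[4,3-b]pyran-5-one (both C2 epimers) | OC1C[C@H](c2ccccc2)c2c(O1)cc(C)oc2=O | intermediate
5 | (4R)-7-methyl-4-phenyl-3,4-dihydro-2H,5H-pyrano[4,3-b]pyran-2,5-dione | O=C1C[C@H](c2ccccc2)c2c(O1)cc(C)oc2=O | intermediate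
6 | potassium tert-butoxide | CC(C)(C)[O-].[K+] | starting material
7 | benzyl bromide | BrCc1ccccc1 | starting material
8 | potassium 3-[(1R)-3-tert-butoxy-3-oxo-1-phenylpropyl]-6-methyl-2-oxo-2H-pyran-4-olate | CC(C)(C)OC(=O)C[C@H](c1ccccc1)c1c([O-])cc(C)oc1=O.[K+] | intermediate
9 | tert-butyl (3R)-3-[4-(benzyloxy)-6-methyl-2-oxo-2H-pyran-3-yl]-3-phenylpropanoate | CC(C)(C)OC(=O)C[C@H](c1ccccc1)c1c(OCc2ccccc2)cc(C)oc1=O | intermediate
10 | 3-[4-(benzyloxy)phenyl]propanoic acid | OC(=O)CCc1ccc(OCc2ccccc2)cc1 | starting material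
11 | N,O-dimethylhydroxylamine hydrochloride | CNOC.Cl | starting material
12 | 1-{3-[4-(benzyloxy)phenyl]propanoyl}-1H-imidazole | O=C(CCc1ccc(OCc2ccccc2)cc1)n1ccnc1 | intermediate
13 | 3-[4-(benzyloxy)phenyl]-N-methoxy-N-methylpropanamide | CON(C)C(=O)CCc1ccc(OCc2ccccc2)cc1 | intermediate
14 | tert-butyl (3R)-3-{4-(benzyloxy)-6-{4-[4-(benzyloxy)phenyl]-2-oxobutyl}-2-oxo-2H-pyran-3-yl}-3-phenylpropanoate | CC(C)(C)OC(=O)C[C@H](c1ccccc1)c1c(OCc2ccccc2)cc(CC(=O)CCc2ccc(OCc3ccccc3)cc2)oc1=O | intermediate
15 | benzyl (2E)-3-(benzyloxy)-9-[4-(benzyloxy)phenyl]-2-[(1R)-3-tert-butoxy-3-oxo-1-phenylpropyl]-5,7-dioxonon-2-enoate | CC(C)(C)OC(=O)C[C@H](c1ccccc1)/C(C(=O)OCc1ccccc1)=C(\OCc1ccccc1)CC(=O)CC(=O)CCc1ccc(OCc2ccccc2)cc1 | intermediate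
16 | tert-butyl (3R)-3-{6-(benzyloxy)-3-{3-[4-(benzyloxy)phenyl]propanoyl}-2,4-dihydroxyphenyl}-3-phenylpropanoate | CC(C)(C)OC(=O)C[C@H](c1ccccc1)c1c(OCc2ccccc2)cc(O)c(C(=O)CCc2ccc(OCc3ccccc3)cc2)c1O | intermediate
17 | (3R)-3-{6-(benzyloxy)-3-{3-[4-(benzyloxy)phenyl]propanoyl}-2,4-dihydroxyphenyl}-3-phenylpropanoic acid | OC(=O)C[C@H](c1ccccc1)c1c(OCc2ccccc2)cc(O)c(C(=O)CCc2ccc(OCc3ccccc3)cc2)c1O | intermediate
18 | (4R)-5-(benzyloxy)-8-{3-[4-(benzyloxy)phenyl]propanoyl}-7-hydroxy-4-phenyl-3,4-dihydro-2H-chromen-2-one | O=C1C[C@H](c2ccccc2)c2c(OCc3ccccc3)cc(O)c(C(=O)CCc3ccc(OCc4ccccc4)cc3)c2O1 | intermediate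
19 | (4R)-5,7-dihydroxy-8-[3-(4-hydroxyphenyl)propanoyl]-4-phenyl-3,4-dihydro-2H-chromen-2-one (CNP0246155.1) | O=C1C[C@H](c2ccccc2)c2c(O)cc(O)c(C(=O)CCc3ccc(O)cc3)c2O1 | target

**Step count**
Total steps: 8. Longest linear sequence: 7 (steps 1, 2, 3, 5, 6, 7, 8).

**Steps most likely to fail**

Step 6 (proposed new method). Ring opening of the enolised, electron-rich pyranone may be too slow, so that cleavage of the side chain or simple recovery of 14 takes over.
The fallback sets out from 5 and returns at 16, and uses the Claisen closure on the substrate type for which it is established, a 4-hydroxy-6-(2-oxoalkyl)-2-pyranone. The benzylation is left out: 5 would be opened with KOtBu as in step 3 and acidified to tert-butyl (3R)-3-(4-hydroxy-6-methyl-2-oxo-2H-pyran-3-yl)-3-phenylpropanoate F1. Its dianion (LiN(iPr)2, 2.1 equiv, THF, −78 °C) would be acylated with 13 to tert-butyl (3R)-3-{6-{4-[4-(benzyloxy)phenyl]-2-oxobutyl}-4-hydroxy-2-oxo-2H-pyran-3-yl}-3-phenylpropanoate F2. Mg(OMe)2 in MeOH would open the pyranone and close ring A to tert-butyl (3R)-3-{3-{3-[4-(benzyloxy)phenyl]propanoyl}-2,4,6-trihydroxyphenyl}-3-phenylpropanoate F3. The hydroxyl para to the acyl group, the only one that is not chelated, would then be benzylated (BnBr, 1 equiv, K2CO3, acetone) to give 16. The place of the protecting group would then rest on a selective alkylation instead of on the ring construction.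

Step 5. Deprotonation next to the ester may compete with metalation of the 6-methyl group and lead to self-condensation.
The fallback sets out from 9 and returns at 17, and takes the α-hydrogens out of play by working on the carboxylate. TFA in CH2Cl2 would cleave 9 to (3R)-3-[4-(benzyloxy)-6-methyl-2-oxo-2H-pyran-3-yl]-3-phenylpropanoic acid F4. Its dianion (LiN(iPr)2, 2.1 equiv) would be acylated with 13 at the methyl group to (3R)-3-{4-(benzyloxy)-6-{4-[4-(benzyloxy)phenyl]-2-oxobutyl}-2-oxo-2H-pyran-3-yl}-3-phenylpropanoic acid F5. The key step run on the carboxylate of F5 (NaOCH2Ph, 4 equiv) would give 17 after acidification, which lactonises as in step 7 to 18.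

Step 3. The ambident pyranolate may be alkylated at the wrong oxygen (giving a 2-benzyloxy-4-pyranone), or the enantiomeric purity from step 1 may be eroded by retro-Michael reaction.
The fallback sets out from 1 and returns at 9, and forms the C4–phenyl bond instead of C4–C4a. Compound 1 would be benzylated at O4 (BnBr, K2CO3, DMF) to 4-(benzyloxy)-6-methyl-2H-pyran-2-one F6 and iodinated at C3 (N-iodosuccinimide, MeCN) to 4-(benzyloxy)-3-iodo-6-methyl-2H-pyran-2-one F7. A Heck reaction with tert-butyl acrylate (Pd(OAc)2, P(o-tolyl)3, Et3N, DMF, 90 °C) would give tert-butyl (2E)-3-[4-(benzyloxy)-6-methyl-2-oxo-2H-pyran-3-yl]prop-2-enoate F8. Hayashi–Miyaura addition of PhB(OH)2 (Rh(acac)(C2H4)2, (S)-BINAP, dioxane–H2O, 100 °C) should then give 9; by the usual model for (E)-3-substituted acrylates, (S)-BINAP should deliver the phenyl group to the face that gives the 3R ester, and the other ligand enantiomer would be used if correlation with 9 from step 3 showed the opposite sense.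

**Further compounds**
F1 | step 6 | tert-butyl (3R)-3-(4-hydroxy-6-methyl-2-oxo-2H-pyran-3-yl)-3-phenylpropanoate | CC(C)(C)OC(=O)C[C@H](c1ccccc1)c1c(O)cc(C)oc1=O
F2 | step 6 | tert-butyl (3R)-3-{6-{4-[4-(benzyloxy)phenyl]-2-oxobutyl}-4-hydroxy-2-oxo-2H-pyran-3-yl}-3-phenylpropanoate | CC(C)(C)OC(=O)C[C@H](c1ccccc1)c1c(O)cc(CC(=O)CCc2ccc(OCc3ccccc3)cc2)oc1=O
F3 | step 6 | tert-butyl (3R)-3-{3-{3-[4-(benzyloxy)phenyl]propanoyl}-2,4,6-trihydroxyphenyl}-3-phenylpropanoate | CC(C)(C)OC(=O)C[C@H](c1ccccc1)c1c(O)cc(O)c(C(=O)CCc2ccc(OCc3ccccc3)cc2)c1O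
F4 | step 5 | (3R)-3-[4-(benzyloxy)-6-methyl-2-oxo-2H-pyran-3-yl]-3-phenylpropanoic acid | OC(=O)C[C@H](c1ccccc1)c1c(OCc2ccccc2)cc(C)oc1=O
F5 | step 5 | (3R)-3-{4-(benzyloxy)-6-{4-[4-(benzyloxy)phenyl]-2-oxobutyl}-2-oxo-2H-pyran-3-yl}-3-phenylpropanoic acid | OC(=O)C[C@H](c1ccccc1)c1c(OCc2ccccc2)cc(CC(=O)CCc2ccc(OCc3ccccc3)cc2)oc1=O
F6 | step 3 | 4-(benzyloxy)-6-methyl-2H-pyran-2-one | Cc1cc(OCc2ccccc2)cc(=O)o1
F7 | step 3 | 4-(benzyloxy)-3-iodo-6-methyl-2H-pyran-2-one | Cc1cc(OCc2ccccc2)c(I)c(=O)o1
F8 | step 3 | tert-butyl (2E)-3-[4-(benzyloxy)-6-methyl-2-oxo-2H-pyran-3-yl]prop-2-enoate | CC(C)(C)OC(=O)/C=C/c1c(OCc2ccccc2)cc(C)oc1=O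
A1 | direct plan | 1-[4-(benzyloxy)-2,6-dihydroxyphenyl]ethan-1-one | CC(=O)c1c(O)cc(OCc2ccccc2)cc1O
A2 | direct plan | (2E)-1-[4-(benzyloxy)-2,6-dihydroxyphenyl]-3-[4-(benzyloxy)phenyl]prop-2-en-1-one | O=C(/C=C/c1ccc(OCc2ccccc2)cc1)c1c(O)cc(OCc2ccccc2)cc1O
A3 | direct plan | (4R)-5-(benzyloxy)-8-[4-(benzyloxy)phenyl]-2-hydroxy-4-phenyl-3,4,8,9-tetrahydro-2H,10H-pyrano[2,3-f]chromen-10-one (epimers at C2 and C8) | OC1C[C@H](c2ccccc2)c2c(OCc3ccccc3)cc3OC(c4ccc(OCc5ccccc5)cc4)CC(=O)c3c2O1
A4 | direct plan | (4R)-5-(benzyloxy)-8-[4-(benzyloxy)phenyl]-4-phenyl-3,4,8,9-tetrahydro-2H,10H-pyrano[2,3-f]chromene-2,10-dione (both C8 epimers) | O=C1C[C@H](c2ccccc2)c2c(OCc3ccccc3)cc3OC(c4ccc(OCc5ccccc5)cc4)CC(=O)c3c2O1
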